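**Two steps.** By the first reading of the delta run you have 15.9% of G for 25.0% of Z lost. Later Z keeps falling while G stands still, so I read each lost Z as either making a G from J or using one up. Equal steps are the zero of the scale: G flat, Z still falling.

| setting | delta | epsilon | flask |
|---|---|---|---|
| Z | 0.17 M | 0.11 M | 0.17 M |
| J | 0.34 M | 0.34 M | 0.340 M |
| L | 0.17 M | 0.17 M | 0.170 M |
| D | 0.034 M | 0.034 M | 0.0340 M |
| remark | the very flask that is asked about, followed so far | run made earlier |  |
| time |  |  | 10 h |

| run | time / h | G / % | Z / % |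
|---|---|---|---|
| delta | 0.833 | 15.9 | 75.0 |
| delta | 1.33 | 19.6 | 62.8 |
| delta | 2.00 | 21.9 | 50.0 |
| delta | 3.00 | 22.1 | 35.5 |
| delta | 5.00 | 21.9 | 20.3 |
| epsilon | 0.833 | 18.3 | 76.3 |
| epsilon | 1.50 | 23.9 | 61.2 |
| epsilon | 3.00 | 29.9 | 37.0 |
| epsilon | 5.00 | 31.4 | 20.2 |
| epsilon | 10.0 | 32.0 | 5.3 |

(standard deviation of a reading: 0.5 percentage points)

1. when, up to 10 h, the flask holds most G
2. the amount of G, in percent of the Z charged, at that time
3. earliest time at which at least nineteen twentieths of that best amount are there
4. latest time at which they still are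



**Two rates.** Early in the delta run, Z falls at 0.345 h⁻¹. Counting G's share of the lost Z, making runs at 0.283 h⁻¹. Between 3.00 h and 5.00 h, G stands near 0.0376 M while Z falls at 0.279 h⁻¹, so each step takes 0.140 h⁻¹. I take making as proportional to c(J), with J at its charge, and using as proportional to c(G). The selectivity factor, the rate constant of using over that of making, is then 4.48. G stops rising where c(J)/c(G) equals it.

**My reckoning.** If J keeps falling, c(G) follows it down, so I expect the peak near 3.00 h, at about 22.1%, with slow loss afterwards.

**The forecast.** It gives 22.2% at 10 h, with a window from 1.7 h to 10 h, holding that “G should stay near 22% to 10 h”.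

**The result.** The flask holds 22.7% at 3.26 h, and the window runs from 1.87 h to 6.82 h.

    L + D → Q (k = 16.0 M⁻¹ h⁻¹)
    L + J → X (k = 2.10 M⁻¹ h⁻¹)
    Z + G → E (k = 4.00 M⁻¹ h⁻¹)
    Z + J → G (k = 0.990 M⁻¹ h⁻¹)

**Neighbour flask.** At the flask's best time c(J)/c(G) stands at 4.04, against 4.48. Now charge 1.4 M of J instead. At 10.0 h that neighbour flask has c(J)/c(G) at 9.93, which is larger than the 4.48 read from the delta run, so by this reckoning making is still ahead of using. Its G stands at 65.7% at the end, equal to its best, against 34.3% of E.

The numbers in the tables are calculated for an exercise.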